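**Plan**

- Numbering used: C1≡C2–C3(Br)–C4–C5–C6(OAc)–C7–C8–C9(OH)–C10(Br)–C11–C12=C13–C14–C15; the oxolane is O1–C4–C5–C6–C7.
- Retrosynthetic cuts, in order: C3–Br (from the C3 alcohol, inversion); ring bond O1–C4 (5-exo opening of a cis-C3/C4 alkynyl epoxide by the C7 hydroxyl, inversion at C4); C7–H and C8–C9 (methyl ketone C7(=O)–C8H3 plus an α-bromoaldehyde C9–C15).
- Enabling feature: ring carbon C7 lies 1,3 to the C9 carbinol, which has the C10 bromide next to it. With the oxolane opened at O1–C4, C7–C8–C9–C10 is the retron of an α-bromoaldehyde aldol followed by chelate-controlled 1,3-syn ketone reduction.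
- Forward order: the C1–C8 epoxy acetoxy ketone is built from methyl (R)-glycidate and a silylated butadiyne, and the C9–C15 bromoaldehyde from pent-1-en-3-ol. A boron aldol with in-situ reduction joins the chain at C8–C9, acid then closes the only ring, and bromination at C3 finishes.
- Stereochemistry: C6 is bought. C4 and C3 are relayed from C6 by hydroxyl-directed epoxidation of a Z-alkene, and each is inverted once later. C10 is set by organocatalytic bromination, and C9 and C7 are relayed from C10 in the key flask. The 12E alkene comes from a Johnson–Claisen rearrangement.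

Key step: step 10

Remark: the facial sense of the prolinol-type catalyst in step 9 is taken from the steric-shielding enamine model, and the antipodal catalyst is used if it proves reversed; aldehyde 14 is configurationally labile and is made and used cold without storage.

Step 1
Reactants: 1 1,4-bis(trimethylsilyl)buta-1,3-diyne; 2 methyl (2R)-oxirane-2-carboxylate (methyl (R)-glycidate)
Product: 4 methyl (2R)-2-hydroxy-7-(trimethylsilyl)hepta-4,6-diynoate, via lithium (trimethylsilyl)butadiynide 3 (not isolated)
Conditions: MeLi·LiBr (1.0 equiv), THF, rt; BF3·OEt2, −78 °C; then 2, −78 °C; aq. NH4Cl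
Reagents that add atoms: none
Why: MeLi cleaves one C–Si bond of 1 to give the lithium diynide, which after complexation with BF3 should open the epoxide of 2 at its CH2 terminus faster than it adds to the ester (BF3-mediated epoxide alkynylation), so the bought stereocentre (later C6) is not touched.

Step 2
Reactants: 4 methyl (2R)-2-hydroxy-7-(trimethylsilyl)hepta-4,6-diynoate
Product: 6 methyl (2R,4Z)-2-hydroxyhept-4-en-6-ynoate, via silylated Z-enyne ester 5 (not isolated)
Conditions: Zn(Cu/Ag), MeOH/H2O (1:1), 40 °C; filter; K2CO3 (cat.), MeOH, rt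
Reagents that add atoms: none
Why: Activated zinc should reduce only the conjugated triple bond that is not silyl-capped, and do so cis (Zn(Cu/Ag) semireduction), giving the Z-alkene needed for a cis-epoxide; K2CO3/MeOH then removes the silyl group (protodesilylation) without affecting the ester.

Step 3
Reactants: 6 methyl (2R,4Z)-2-hydroxyhept-4-en-6-ynoate
Product: 7 (2R,4Z)-2-hydroxy-N-methoxy-N-methylhept-4-en-6-ynamide
Conditions: MeNH(OMe)·HCl, i-PrMgCl (excess), THF, −20 → 0 °C; aq. NH4Cl
Reagents that add atoms: N,O-dimethylhydroxylamine hydrochloride, CNOC.Cl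
Why: Aminolysis of the methyl ester by the chloromagnesium amide (Weinreb amide formation); the magnesium alkoxide formed first shields the α-stereocentre from epimerisation.

Step 4
Reactants: 7 (2R,4Z)-2-hydroxy-N-methoxy-N-methylhept-4-en-6-ynamide
Product: 8 (2R)-3-[(2S,3R)-3-ethynyloxiran-2-yl]-2-hydroxy-N-methoxy-N-methylpropanamide
Conditions: VO(acac)2 (5 mol %), t-BuOOH (anhydrous), CH2Cl2, 0 °C → rt
Reagents that add atoms: tert-butyl hydroperoxide, CC(C)(C)OO
Why: Hydroxyl-directed vanadium-catalysed epoxidation of a homoallylic alcohol: the vanadate ester of the C6 hydroxyl delivers oxygen through a chair-like transition state with the amide-bearing substituent equatorial and the Z-alkene turned away from C6 to avoid allylic strain, which should place the new C4–O bond 1,3-syn to the C6 oxygen (C4 S) and, stereospecifically from the Z-alkene, give C3 R; the alkyne is inert.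

Step 5
Reactants: 8 (2R)-3-[(2S,3R)-3-ethynyloxiran-2-yl]-2-hydroxy-N-methoxy-N-methylpropanamide
Product: 9 (3R)-4-[(2S,3R)-3-ethynyloxiran-2-yl]-3-hydroxybutan-2-one
Conditions: MeLi (3.3 equiv), THF, −78 °C; AcOH quench at −78 °C
Reagents that add atoms: methyllithium, [Li]C
Why: Weinreb ketone synthesis: MeLi adds once to the N-methoxy amide (chelated tetrahedral intermediate) at −78 °C, where the epoxide is inert and the hydroxyl and alkyne are only deprotonated; this methyl group is C8.

Step 6
Reactants: 9 (3R)-4-[(2S,3R)-3-ethynyloxiran-2-yl]-3-hydroxybutan-2-one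
Product: 10 (2R)-1-[(2S,3R)-3-ethynyloxiran-2-yl]-3-oxobutan-2-yl acetate
Conditions: Ac2O, pyridine, DMAP (cat.), CH2Cl2, 0 °C
Reagents that add atoms: acetic anhydride, CC(=O)OC(C)=O
Why: DMAP-catalysed O-acylation installs the C6 acetate of the target before the aldol, so that the C6 and C9 oxygens never need to be told apart later.

Step 7
Reactants: 11 pent-1-en-3-ol (racemic)
Product: 12 ethyl (4E)-hept-4-enoate
Conditions: MeC(OEt)3 (5 equiv), EtCO2H (cat.), 140 °C, EtOH distilled off
Reagents that add atoms: triethyl orthoacetate, CCOC(C)(OCC)OCC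
Why: Johnson–Claisen rearrangement: the ketene acetal formed in situ undergoes a [3,3]-shift through a chair with the ethyl group equatorial, which should give the E-alkene (C12=C13) and consumes the racemic carbinol centre.

Step 8
Reactants: 12 ethyl (4E)-hept-4-enoate
Product: 13 (4E)-hept-4-enal
Conditions: DIBAL-H (1.05 equiv), CH2Cl2, −78 °C; Rochelle salt
Reagents that add atoms: none
Why: Partial ester reduction: the aluminium hemiacetal is stable at −78 °C and releases the aldehyde on work-up.

Step 9
Reactants: 13 (4E)-hept-4-enal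
Product: 14 (2R,4E)-2-bromohept-4-enal
Conditions: (R)-2-{bis[3,5-bis(trifluoromethyl)phenyl](trimethylsilyloxy)methyl}pyrrolidine (10 mol %), 4,4-dibromo-2,6-di-tert-butylcyclohexa-2,5-dien-1-one, PhCO2H (cat.), CH2Cl2/pentane, −40 °C; cold filtration through silica, used at once
Reagents that add atoms: 4,4-dibromo-2,6-di-tert-butylcyclohexa-2,5-dien-1-one, O=C1C(C(C)(C)C)=CC(Br)(Br)C=C1C(C)(C)C
Why: Enamine catalysis (organocatalytic α-bromination): the bulky diaryl(silyloxy)methyl group shields one face of the E-enamine so that the bromine donor attacks the other, setting C10 (R); the enamine is far more nucleophilic than the isolated alkene, which should be left alone.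

Step 10
Reactants: 10 (2R)-1-[(2S,3R)-3-ethynyloxiran-2-yl]-3-oxobutan-2-yl acetate; 14 (2R,4E)-2-bromohept-4-enal
Product: 17 (2R,3R,5S,6R,8E)-6-bromo-1-[(2S,3R)-3-ethynyloxiran-2-yl]-3,5-dihydroxyundec-8-en-2-yl acetate, via dicyclohexylboron enolate 15 (not isolated), via boron aldolate 16 (not isolated)
Conditions: (c-Hex)2BCl, Et3N, Et2O, −78 → −20 °C; 14, −78 °C; LiBH4, THF, −78 °C; pH 7 buffer, MeOH, H2O2, 0 °C; product used directly
Reagents that add atoms: none
Why: Soft enolisation with (c-Hex)2BCl/Et3N should take place at the unhindered methyl group (C8) and not at the acetoxy-bearing C6–H, as is usual for α-acyloxy ketones, and the boron enolate adds to the aldehyde through a closed six-membered (Zimmerman–Traxler-type) transition state, forming C8–C9. The new C9 centre is controlled by C10: in the Cornforth (polar Felkin–Anh) arrangement the C–Br dipole opposes the carbonyl and the enolate attacks past hydrogen, giving the 9,10-anti bromohydrin, and any 1,4-induction from the C6 acetoxy centre is expected to be 1,4-syn and therefore matched. LiBH4 then reduces the boron aldolate in the same flask through its six-membered boron chelate with external axial hydride delivery, so that C7 is set 1,3-syn to C9; the closest known reaction type is the boron aldol with in-situ syn-reduction, here combined with the halohydrin aldol of α-haloaldehydes. No ring is closed in this step (the oxolane closes in step 11 in the 5-exo-tet mode). The step needs chemoselectivity for the ketone/aldehyde pair over the epoxide, acetate, alkyne and C–Br bonds, which the low temperature, the amine-buffered chloroborane and the mild borohydride should secure, and it needs 14 to keep its configuration, for which it is made and used cold.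

Step 11
Reactants: 17 (2R,3R,5S,6R,8E)-6-bromo-1-[(2S,3R)-3-ethynyloxiran-2-yl]-3,5-dihydroxyundec-8-en-2-yl acetate
Product: 18 (2R,3R,5R)-2-[(2S,3R,5E)-3-bromo-2-hydroxyoct-5-en-1-yl]-5-[(1R)-1-hydroxyprop-2-yn-1-yl]oxolan-3-yl acetate
Conditions: CSA (10 mol %), CH2Cl2, 0 °C
Reagents that add atoms: none
Why: Acid-catalysed intramolecular epoxide opening (5-exo-tet): the C7 hydroxyl attacks C4 with inversion (S → R) to close the all-cis oxolane and release the C3 hydroxyl with retention; exo attack is expected because an ethynyl group does not stabilise positive charge at C3, and the bromohydrin and acetate are inert to catalytic acid at 0 °C.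

Step 12
Reactants: 18 (2R,3R,5R)-2-[(2S,3R,5E)-3-bromo-2-hydroxyoct-5-en-1-yl]-5-[(1R)-1-hydroxyprop-2-yn-1-yl]oxolan-3-yl acetate
Product: 19 (2R,3R,5R)-5-[(1S)-1-bromoprop-2-yn-1-yl]-2-[(2S,3R,5E)-3-bromo-2-hydroxyoct-5-en-1-yl]oxolan-3-yl acetate
Conditions: CBr4 (1.3 equiv), PPh3 (1.3 equiv), CH2Cl2, −20 → 0 °C
Reagents that add atoms: carbon tetrabromide, BrC(Br)(Br)Br
Why: Appel reaction: SN2 displacement of the propargylic oxyphosphonium ion by bromide inverts C3 (R → S); the propargylic centre should be displaced much faster than the hindered C9 centre deactivated by its neighbouring bromide, whose oxyphosphonium salt, if formed, reverts to the alcohol on aqueous work-up.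

**Compound list**

1 | 1,4-bis(trimethylsilyl)buta-1,3-diyne | C[Si](C)(C)C#CC#C[Si](C)(C)C | starting material
2 | methyl (2R)-oxirane-2-carboxylate | COC(=O)[C@H]1CO1 | starting material
3 | lithium 4-(trimethylsilyl)buta-1,3-diyn-1-ide | [Li]C#CC#C[Si](C)(C)C | intermediate
4 | methyl (2R)-2-hydroxy-7-(trimethylsilyl)hepta-4,6-diynoate | COC(=O)[C@H](O)CC#CC#C[Si](C)(C)C | intermediate
5 | methyl (2R,4Z)-2-hydroxy-7-(trimethylsilyl)hept-4-en-6-ynoate | COC(=O)[C@H](O)C/C=C\C#C[Si](C)(C)C | intermediate
6 | methyl (2R,4Z)-2-hydroxyhept-4-en-6-ynoate | COC(=O)[C@H](O)C/C=C\C#C | intermediate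
7 | (2R,4Z)-2-hydroxy-N-methoxy-N-methylhept-4-en-6-ynamide | CON(C)C(=O)[C@H](O)C/C=C\C#C | intermediate
8 | (2R)-3-[(2S,3R)-3-ethynyloxiran-2-yl]-2-hydroxy-N-methoxy-N-methylpropanamide | C#C[C@H]1O[C@H]1C[C@@H](O)C(=O)N(C)OC | intermediate
9 | (3R)-4-[(2S,3R)-3-ethynyloxiran-2-yl]-3-hydroxybutan-2-one | C#C[C@H]1O[C@H]1C[C@@H](O)C(C)=O | intermediate
10 | (2R)-1-[(2S,3R)-3-ethynyloxiran-2-yl]-3-oxobutan-2-yl acetate | C#C[C@H]1O[C@H]1C[C@@H](OC(C)=O)C(C)=O | intermediate
11 | pent-1-en-3-ol (racemic) | C=CC(O)CC | starting material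
12 | ethyl (4E)-hept-4-enoate | CCOC(=O)CC/C=C/CC | intermediate
13 | (4E)-hept-4-enal | O=CCC/C=C/CC | intermediate
14 | (2R,4E)-2-bromohept-4-enal | O=C[C@H](Br)C/C=C/CC | intermediate
15 | (2R)-3-[(dicyclohexylboranyl)oxy]-1-[(2S,3R)-3-ethynyloxiran-2-yl]but-3-en-2-yl acetate (boron enolate) | C#C[C@H]1O[C@H]1C[C@@H](OC(C)=O)C(=C)OB(C1CCCCC1)C1CCCCC1 | intermediate
16 | (2R,5S,6R,8E)-6-bromo-5-[(dicyclohexylboranyl)oxy]-1-[(2S,3R)-3-ethynyloxiran-2-yl]-3-oxoundec-8-en-2-yl acetate (boron aldolate) | C#C[C@H]1O[C@H]1C[C@@H](OC(C)=O)C(=O)C[C@H](OB(C1CCCCC1)C1CCCCC1)[C@H](Br)C/C=C/CC | intermediate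
17 | (2R,3R,5S,6R,8E)-6-bromo-1-[(2S,3R)-3-ethynyloxiran-2-yl]-3,5-dihydroxyundec-8-en-2-yl acetate | C#C[C@H]1O[C@H]1C[C@@H](OC(C)=O)[C@H](O)C[C@H](O)[C@H](Br)C/C=C/CC | intermediate
18 | (2R,3R,5R)-2-[(2S,3R,5E)-3-bromo-2-hydroxyoct-5-en-1-yl]-5-[(1R)-1-hydroxyprop-2-yn-1-yl]oxolan-3-yl acetate | C#C[C@@H](O)[C@H]1C[C@@H](OC(C)=O)[C@@H](C[C@H](O)[C@H](Br)C/C=C/CC)O1 | intermediate
19 | (2R,3R,5R)-5-[(1S)-1-bromoprop-2-yn-1-yl]-2-[(2S,3R,5E)-3-bromo-2-hydroxyoct-5-en-1-yl]oxolan-3-yl acetate | C#C[C@H](Br)[C@H]1C[C@@H](OC(C)=O)[C@@H](C[C@H](O)[C@H](Br)C/C=C/CC)O1 | target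

**Step count and risks**

Total step count: 12. Longest linear sequence: 9 (steps 1–6, then 10–12).

Steps most likely to fail:

1. Step 10. What may go wrong: erosion of the configuration of the α-bromoaldehyde before C–C bond formation, ring-opening of the alkynyl epoxide by the Lewis-acidic chloroborane, or 1,2-acyl migration after the reduction. The fallback sets out from 10 (with 14) and replaces the one-pot boron sequence by two separate operations. The lithium enolate of 10 (LiHMDS, THF, −78 °C, short enolisation time) is added to 14 in the manner of the lithium-enolate halohydrin aldol and quenched cold with AcOH, to isolate the ketol (2R,5S,6R,8E)-6-bromo-1-[(2S,3R)-3-ethynyloxiran-2-yl]-5-hydroxy-3-oxoundec-8-en-2-yl acetate F1. A Narasaka–Prasad reduction (Et2BOMe, NaBH4, THF/MeOH, −78 °C) then returns to the route at 17.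

2. Step 12. What may go wrong: loss of chemoselectivity between the two secondary hydroxyls (activation at C9, helped by the neighbouring bromine), SN2′ attack leading to a bromoallene, or partial epimerisation of the propargylic bromide by bromide ion. The fallback sets out from 18 and protects C9 before the bromination. MnO2 (CH2Cl2, rt) should oxidise only the propargylic alcohol, to the ynone (2R,3R,5R)-2-[(2S,3R,5E)-3-bromo-2-hydroxyoct-5-en-1-yl]-5-(prop-2-ynoyl)oxolan-3-yl acetate F2. TESOTf/2,6-lutidine then silylates the one remaining hydroxyl, to (2R,3R,5R)-2-[(2S,3R,5E)-3-bromo-2-(triethylsilyloxy)oct-5-en-1-yl]-5-(prop-2-ynoyl)oxolan-3-yl acetate F3. CBS reduction ((S)-Me-oxazaborolidine, catecholborane, −78 °C; the antipode if the sense proves reversed) regenerates the (1R)-carbinol (2R,3R,5R)-2-[(2S,3R,5E)-3-bromo-2-(triethylsilyloxy)oct-5-en-1-yl]-5-[(1R)-1-hydroxyprop-2-yn-1-yl]oxolan-3-yl acetate F4. The Appel reaction, now on the only free hydroxyl, gives (2R,3R,5R)-5-[(1S)-1-bromoprop-2-yn-1-yl]-2-[(2S,3R,5E)-3-bromo-2-(triethylsilyloxy)oct-5-en-1-yl]oxolan-3-yl acetate F5, and HF·pyridine (THF, 0 °C) removes the silyl group to come back at 19.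

3. Step 4. What may go wrong: slow oxygen transfer to the electron-poor enyne alkene, insufficient facial selectivity of the directed delivery, or Lewis-acid-induced cyclisation of the epoxy alcohol once formed. The fallback sets out from 7 and changes from substrate control to catalyst control: a Shi epoxidation with the glucose-derived oxazolidinone ketone used for cis-olefins (Oxone, K2CO3/AcOH buffer at pH about 8, DME/dimethoxymethane–water, −10 °C) should give 8 directly, where it rejoins the route; no compound outside the list arises (none F0).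

Further compounds
F1 | step 10 | (2R,5S,6R,8E)-6-bromo-1-[(2S,3R)-3-ethynyloxiran-2-yl]-5-hydroxy-3-oxoundec-8-en-2-yl acetate | C#C[C@H]1O[C@H]1C[C@@H](OC(C)=O)C(=O)C[C@H](O)[C@H](Br)C/C=C/CC
F2 | step 12 | (2R,3R,5R)-2-[(2S,3R,5E)-3-bromo-2-hydroxyoct-5-en-1-yl]-5-(prop-2-ynoyl)oxolan-3-yl acetate | C#CC(=O)[C@H]1C[C@@H](OC(C)=O)[C@@H](C[C@H](O)[C@H](Br)C/C=C/CC)O1
F3 | step 12 | (2R,3R,5R)-2-[(2S,3R,5E)-3-bromo-2-(triethylsilyloxy)oct-5-en-1-yl]-5-(prop-2-ynoyl)oxolan-3-yl acetate | C#CC(=O)[C@H]1C[C@@H](OC(C)=O)[C@@H](C[C@H](O[Si](CC)(CC)CC)[C@H](Br)C/C=C/CC)O1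
F4 | step 12 | (2R,3R,5R)-2-[(2S,3R,5E)-3-bromo-2-(triethylsilyloxy)oct-5-en-1-yl]-5-[(1R)-1-hydroxyprop-2-yn-1-yl]oxolan-3-yl acetate | C#C[C@@H](O)[C@H]1C[C@@H](OC(C)=O)[C@@H](C[C@H](O[Si](CC)(CC)CC)[C@H](Br)C/C=C/CC)O1
F5 | step 12 | (2R,3R,5R)-5-[(1S)-1-bromoprop-2-yn-1-yl]-2-[(2S,3R,5E)-3-bromo-2-(triethylsilyloxy)oct-5-en-1-yl]oxolan-3-yl acetate | C#C[C@H](Br)[C@H]1C[C@@H](OC(C)=O)[C@@H](C[C@H](O[Si](CC)(CC)CC)[C@H](Br)C/C=C/CC)O1
F0 | step 4 | none | none
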